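**Plan**
- Retrosynthesis: the methyl ester comes from methanolysis of an aryl lactone (O7–C1'), and the lactone from a lactol.
- The lactol is cut at C8–C3' and O7–C1' into (E)-hex-2-enal and a 6-prenyl-5,7-dihydroxychromanone. This works because, once C6 carries the prenyl group, C8 is the only aromatic CH and sits next to the 7-OH, so the new chain can be locked as a six-membered lactol on O7.
- The prenyl group is cut back to a C6-allyl group (cross-metathesis), and that to an O5-allyl ether (Claisen shift).
- The chromanone ring is cut at C4–C4a (Friedel–Crafts acylation) and O1–C2 (Mitsunobu ether) into 3,5-bis(benzyloxy)phenol and an anti-3-hydroxy-2-methylbutanoate.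
- Forward order: aryl ether, chromanone ring, C6 allyl, prenyl, then the lactol ring with the hexanal chain, oxidation, ring opening.
- Stereochemistry: C3 from Fráter–Seebach methylation of (S)-3-hydroxybutanoate, C2 from Mitsunobu inversion (cis, 2R,3S), C3' from the (S)-diphenylprolinol silyl ether catalyst.

Key step: step 10

Remark: chromanone numbering (O1, C2, C3, C4, C4a, C5–C8, C8a) is used throughout; the hexanoate chain is C1' (ester carbon) to C6'; the cis-2,3-dimethyl ring corresponds to 2R,3S.

**Route**

Step 1
Reactants: 1 tert-butyl (S)-3-hydroxybutanoate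
Product: 2 tert-butyl (2S,3S)-3-hydroxy-2-methylbutanoate
Conditions: LDA (2.2 equiv), THF, −78 to −20 °C; then MeI, DMPU, −78 to 0 °C
Reagents that add atoms: iodomethane, CI
Why: Fráter–Seebach alkylation, in which the chelated lithium alkoxide–enolate dianion should take up iodomethane on the face opposite the C3 methyl group, setting C2 as S (anti, 2S,3S) while C3 is untouched.

Step 2
Reactants: 2 tert-butyl (2S,3S)-3-hydroxy-2-methylbutanoate; 3 3,5-bis(benzyloxy)phenol
Product: 4 tert-butyl (2S,3R)-3-[3,5-bis(benzyloxy)phenoxy]-2-methylbutanoate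
Conditions: PPh3, DIAD, toluene, 0 °C to rt
Reagents that add atoms: none
Why: Mitsunobu etherification, in which the phenol displaces the oxyphosphonium of the secondary alcohol by SN2 with inversion (3S to 3R), giving the relative configuration needed for a cis-chromanone; a non-polar solvent and low temperature should hold back elimination to the tiglate.

Step 3
Reactants: 4 tert-butyl (2S,3R)-3-[3,5-bis(benzyloxy)phenoxy]-2-methylbutanoate
Product: 7 (2R,3S)-5,7-bis(benzyloxy)-2,3-dimethylchroman-4-one, via free carboxylic acid 5 (not isolated), via mixed trifluoroacetic anhydride 6 (not isolated)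
Conditions: TFA, CH2Cl2, 0 °C to rt; evaporate; then TFAA, CH2Cl2, 0 °C
Reagents that add atoms: none
Why: Acidolysis of the tert-butyl ester followed by intramolecular Friedel–Crafts acylation through the mixed anhydride, which the trioxygenated ring should undergo at 0 °C without a Lewis acid; the two positions ortho to the ether oxygen are equivalent by symmetry so only one chromanone can form, every free ring carbon is flanked by two alkoxy groups and is too hindered for tert-butylation, and the two stereocentres (acid C3 becomes C2, acid C2 becomes C3) are not touched.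

Step 4
Reactants: 7 (2R,3S)-5,7-bis(benzyloxy)-2,3-dimethylchroman-4-one
Product: 8 (2R,3S)-5,7-dihydroxy-2,3-dimethylchroman-4-one
Conditions: H2 (1 atm), 10% Pd/C, EtOAc, rt
Reagents that add atoms: none
Why: Hydrogenolysis of aryl benzyl ethers; the ketone is a vinylogous ester of three ring oxygens and should resist reduction, and the neutral medium leaves C2 and C3 alone.

Step 5
Reactants: 8 (2R,3S)-5,7-dihydroxy-2,3-dimethylchroman-4-one
Product: 9 (2R,3S)-5-hydroxy-2,3-dimethyl-7-(triisopropylsilyloxy)chroman-4-one
Conditions: TIPSCl (1.05 equiv), imidazole, DMF, 0 °C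
Reagents that add atoms: chlorotriisopropylsilane, CC(C)[Si](Cl)(C(C)C)C(C)C
Why: Selective phenol silylation, because the 7-OH (para to the carbonyl, unhindered, more acidic) reacts while the 5-OH is held in a hydrogen bond to C4=O; the bulky TIPS group is chosen because an aryl silyl ether para to a ketone is otherwise labile.

Step 6
Reactants: 9 (2R,3S)-5-hydroxy-2,3-dimethyl-7-(triisopropylsilyloxy)chroman-4-one; 10 prop-2-en-1-ol (allyl alcohol)
Product: 11 (2R,3S)-5-(allyloxy)-2,3-dimethyl-7-(triisopropylsilyloxy)chroman-4-one
Conditions: PPh3, DIAD, THF, 0 °C to rt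
Reagents that add atoms: none
Why: Mitsunobu O-alkylation of the chelated 5-OH with a primary allylic alcohol, a near-neutral etherification that avoids the carbonate bases able to epimerise or open a 3-substituted chromanone.

Step 7
Reactants: 11 (2R,3S)-5-(allyloxy)-2,3-dimethyl-7-(triisopropylsilyloxy)chroman-4-one
Product: 12 (2R,3S)-6-allyl-5-hydroxy-2,3-dimethyl-7-(triisopropylsilyloxy)chroman-4-one
Conditions: Eu(fod)3 [tris(6,6,7,7,8,8,8-heptafluoro-2,2-dimethyloctane-3,5-dionato)europium] (10 mol%), CHCl3, 70 °C, sealed tube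
Reagents that add atoms: none
Why: Lewis-acid-catalysed aromatic Claisen rearrangement, in which chelation of trivalent europium between O5 and the C4 carbonyl speeds the [3,3] shift; it can end only at C6 because the other ortho carbon C4a is quaternary, and with an unsubstituted allyl group the dienone should tautomerise to the phenol faster than a Cope shift to C8.

Step 8
Reactants: 12 (2R,3S)-6-allyl-5-hydroxy-2,3-dimethyl-7-(triisopropylsilyloxy)chroman-4-one; 13 2-methylbut-2-ene
Product: 14 (2R,3S)-5-hydroxy-2,3-dimethyl-6-(3-methylbut-2-enyl)-7-(triisopropylsilyloxy)chroman-4-one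
Conditions: second-generation Grubbs catalyst RuCl2(=CHPh)(H2IMes)(PCy3) (5 mol%), CH2Cl2/2-methylbut-2-ene, 40 °C
Reagents that add atoms: none
Why: Olefin cross-metathesis of a terminal allylarene with 2-methylbut-2-ene, a standard allyl-to-prenyl exchange that releases propene and tolerates the chelated phenol, the ketone and the silyl ether.

Step 9
Reactants: 14 (2R,3S)-5-hydroxy-2,3-dimethyl-6-(3-methylbut-2-enyl)-7-(triisopropylsilyloxy)chroman-4-one
Product: 15 (2R,3S)-5,7-dihydroxy-2,3-dimethyl-6-(3-methylbut-2-enyl)chroman-4-one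
Conditions: TBAF, AcOH, THF, 0 °C
Reagents that add atoms: none
Why: Fluoride desilylation of an aryl silyl ether, buffered with acetic acid so that no basic fluoride or free phenoxide can epimerise C3.

Step 10
Reactants: 15 (2R,3S)-5,7-dihydroxy-2,3-dimethyl-6-(3-methylbut-2-enyl)chroman-4-one; 16 (E)-hex-2-enal
Product: 18 (2R,3S,10R)-5,8-dihydroxy-2,3-dimethyl-6-(3-methylbut-2-enyl)-10-propyl-2,3,9,10-tetrahydro-4H,8H-pyrano[2,3-f]chromen-4-one (O7 lactol as a mixture of lactol anomers), via open-chain aldehyde 17 (not isolated)
Conditions: (S)-α,α-diphenylprolinol trimethylsilyl ether (20 mol%), PhCO2H (20 mol%), toluene, 0 °C to rt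
Reagents that add atoms: none
Why: The enal and the secondary amine condense, with benzoic acid assisting, to an E-configured s-trans iminium ion whose β-carbon C3' is attacked by C8 of the phenol (ortho to the free 7-OH, para to the 5-OH); rearomatisation, protonation of the enamine and hydrolysis release aldehyde 17 and the catalyst. The closest known reaction is the diarylprolinol-silyl-ether-catalysed Friedel–Crafts alkylation and hemiacetalisation of naphthols and other electron-rich phenols with enals to 4-substituted chroman-2-ols. The one ring that closes is the six-membered lactol, formed by 6-exo-trig addition of O7 to the aldehyde carbon C1'. The new centre C3' is set by the catalyst, whose diphenyl(silyloxy)methyl group shields one face of the iminium ion; on the usual shielding model the S catalyst and an aliphatic enal should give the R configuration, and the remote C2 and C3 centres are not expected to interfere. Site selectivity among ring carbons is secured by the substrate, since C6 carries the prenyl group and C8 is the only ring carbon left with a hydrogen; the hindered iminium ion favours 1,4- over 1,2-attack, and lactol formation withdraws the aldehyde from further aminocatalysis. The buffered amine and weak-acid medium at or below room temperature is chosen so that C3 of the cis-chromanone should not epimerise.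

Step 11
Reactants: 18 the O7 lactol (2R,3S,10R)-5,8-dihydroxy-2,3-dimethyl-6-(3-methylbut-2-enyl)-10-propyl-2,3,9,10-tetrahydro-4H,8H-pyrano[2,3-f]chromen-4-one
Product: 19 (2R,3S,10R)-5-hydroxy-2,3-dimethyl-6-(3-methylbut-2-enyl)-10-propyl-2,3,9,10-tetrahydro-4H,8H-pyrano[2,3-f]chromene-4,8-dione
Conditions: Ag2CO3 on Celite, toluene, 80 °C
Reagents that add atoms: none
Why: Fétizon oxidation, in which monovalent silver on Celite turns lactols into lactones quickly under neutral heterogeneous conditions that should leave the prenyl alkene, the chelated phenol and the three stereocentres untouched.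

Step 12
Reactants: 19 (2R,3S,10R)-5-hydroxy-2,3-dimethyl-6-(3-methylbut-2-enyl)-10-propyl-2,3,9,10-tetrahydro-4H,8H-pyrano[2,3-f]chromene-4,8-dione
Product: 20 methyl (R)-3-[(2R,3S)-5,7-dihydroxy-2,3-dimethyl-6-(3-methylbut-2-enyl)-4-oxochroman-8-yl]hexanoate
Conditions: MeOH, camphorsulfonic acid (10 mol%), rt; NaHCO3 quench
Reagents that add atoms: methanol, CO
Why: Acid-catalysed transesterification (methanolysis) of an aryl lactone whose leaving group is a phenol para to the C4 carbonyl, so ring opening in methanol should be easy and re-closure slow, giving the methyl ester and the free 7-OH without touching C2, C3 or C3'.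

**Compound list**

1 | tert-butyl (S)-3-hydroxybutanoate | C[C@H](O)CC(=O)OC(C)(C)C | starting material
2 | tert-butyl (2S,3S)-3-hydroxy-2-methylbutanoate | C[C@H](O)[C@H](C)C(=O)OC(C)(C)C | intermediate
3 | 3,5-bis(benzyloxy)phenol | Oc1cc(OCc2ccccc2)cc(OCc2ccccc2)c1 | starting material
4 | tert-butyl (2S,3R)-3-[3,5-bis(benzyloxy)phenoxy]-2-methylbutanoate | C[C@@H](Oc1cc(OCc2ccccc2)cc(OCc2ccccc2)c1)[C@H](C)C(=O)OC(C)(C)C | intermediate
5 | (2S,3R)-3-[3,5-bis(benzyloxy)phenoxy]-2-methylbutanoic acid | C[C@@H](Oc1cc(OCc2ccccc2)cc(OCc2ccccc2)c1)[C@H](C)C(=O)O | intermediate (not isolated)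
6 | (2S,3R)-3-[3,5-bis(benzyloxy)phenoxy]-2-methylbutanoic trifluoroacetic anhydride | C[C@@H](Oc1cc(OCc2ccccc2)cc(OCc2ccccc2)c1)[C@H](C)C(=O)OC(=O)C(F)(F)F | intermediate (not isolated)
7 | (2R,3S)-5,7-bis(benzyloxy)-2,3-dimethylchroman-4-one | c1c(OCc3ccccc3)cc(OCc3ccccc3)c2c1O[C@H](C)[C@H](C)C2=O | intermediate
8 | (2R,3S)-5,7-dihydroxy-2,3-dimethylchroman-4-one | c1c(O)cc(O)c2c1O[C@H](C)[C@H](C)C2=O | intermediate
9 | (2R,3S)-5-hydroxy-2,3-dimethyl-7-(triisopropylsilyloxy)chroman-4-one | c1c(O[Si](C(C)C)(C(C)C)C(C)C)cc(O)c2c1O[C@H](C)[C@H](C)C2=O | intermediate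
10 | prop-2-en-1-ol | C=CCO | starting material
11 | (2R,3S)-5-(allyloxy)-2,3-dimethyl-7-(triisopropylsilyloxy)chroman-4-one | c1c(O[Si](C(C)C)(C(C)C)C(C)C)cc(OCC=C)c2c1O[C@H](C)[C@H](C)C2=O | intermediate
12 | (2R,3S)-6-allyl-5-hydroxy-2,3-dimethyl-7-(triisopropylsilyloxy)chroman-4-one | c1c(O[Si](C(C)C)(C(C)C)C(C)C)c(CC=C)c(O)c2c1O[C@H](C)[C@H](C)C2=O | intermediate
13 | 2-methylbut-2-ene | CC=C(C)C | starting material
14 | (2R,3S)-5-hydroxy-2,3-dimethyl-6-(3-methylbut-2-enyl)-7-(triisopropylsilyloxy)chroman-4-one | c1c(O[Si](C(C)C)(C(C)C)C(C)C)c(CC=C(C)C)c(O)c2c1O[C@H](C)[C@H](C)C2=O | intermediate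
15 | (2R,3S)-5,7-dihydroxy-2,3-dimethyl-6-(3-methylbut-2-enyl)chroman-4-one | c1c(O)c(CC=C(C)C)c(O)c2c1O[C@H](C)[C@H](C)C2=O | intermediate
16 | (E)-hex-2-enal | CCC/C=C/C=O | starting material
17 | (R)-3-[(2R,3S)-5,7-dihydroxy-2,3-dimethyl-6-(3-methylbut-2-enyl)-4-oxochroman-8-yl]hexanal | CCC[C@H](CC=O)c1c(O)c(CC=C(C)C)c(O)c2c1O[C@H](C)[C@H](C)C2=O | intermediate (not isolated)
18 | (2R,3S,10R)-5,8-dihydroxy-2,3-dimethyl-6-(3-methylbut-2-enyl)-10-propyl-2,3,9,10-tetrahydro-4H,8H-pyrano[2,3-f]chromen-4-one, O7 lactol, both anomers | CCC[C@@H]1CC(O)Oc2c(CC=C(C)C)c(O)c3c(c12)O[C@H](C)[C@H](C)C3=O | intermediate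
19 | (2R,3S,10R)-5-hydroxy-2,3-dimethyl-6-(3-methylbut-2-enyl)-10-propyl-2,3,9,10-tetrahydro-4H,8H-pyrano[2,3-f]chromene-4,8-dione | CCC[C@@H]1CC(=O)Oc2c(CC=C(C)C)c(O)c3c(c12)O[C@H](C)[C@H](C)C3=O | intermediate
20 | methyl (R)-3-[(2R,3S)-5,7-dihydroxy-2,3-dimethyl-6-(3-methylbut-2-enyl)-4-oxochroman-8-yl]hexanoate | CCC[C@H](CC(=O)OC)c1c(O)c(CC=C(C)C)c(O)c2c1O[C@H](C)[C@H](C)C2=O | target

**Step count and risks**

Total step count: 12. Longest linear sequence: 12 steps (1 to 20).

Steps most likely to fail:

1. Step 10. The acylated phloroglucinol ring may be too weak a nucleophile, so that enal self-condensation or 1,2-attack leading to a 2H-chromene outruns the conjugate addition; facial selectivity may be poor; or the amine may epimerise C3. The fallback sets out from 15 and comes back at 19. Knoevenagel condensation of butanal with Meldrum's acid should give 5-butylidene-2,2-dimethyl-1,3-dioxane-4,6-dione F1. Its Yb(OTf)3-catalysed Friedel–Crafts conjugate addition at C8 of 15 (nitromethane, gentle warming), followed by lactonisation through O7 with loss of acetone and carbon dioxide, should give lactone 19 directly, together with its C10 epimer, the (2R,3S,10S)-lactone F2. This amine-free annulation forms the same C8–C3' and O7–C1' bonds at the lactone oxidation level but gives up catalyst control, so 19 and F2 would be separated by chromatography before step 12.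

2. Step 2. The activated β-hydroxy ester may eliminate to the tiglate faster than the phenol substitutes. The fallback sets out from 2 and comes back at 5. TFA cleavage of the tert-butyl ester should give (2S,3S)-3-hydroxy-2-methylbutanoic acid F3. Carboxyl-activating lactonisation (PhSO2Cl, pyridine, 0 °C), which retains C3, should give the trans β-lactone (3S,4S)-3,4-dimethyloxetan-2-one F4. The sodium salt of phenol 3 should open F4 at C4 by SN2 alkyl–oxygen cleavage with inversion, giving acid 5 without an ester to remove; 5 is then cyclised with TFAA to 7 as in step 3.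

3. Step 7. The shift next to the bulky silyl ether may be slow, partial migration to C8 may occur, or the Lewis acid may enolise C3 on prolonged heating. The fallback sets out from 9 and comes back at 14, by-passing steps 6 to 8. Iodination ortho to the free chelated 5-OH (N-iodosuccinimide, CH2Cl2, 0 °C) should give (2R,3S)-5-hydroxy-6-iodo-2,3-dimethyl-7-(triisopropylsilyloxy)chroman-4-one F5. Stille coupling of F5 with tributyl(3-methylbut-2-enyl)stannane under Pd(PPh3)4 (zerovalent palladium) in DMF should install the linear prenyl group and give 14.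

**Further compounds**

F1 | step 10 | 5-butylidene-2,2-dimethyl-1,3-dioxane-4,6-dione | CCCC=C1C(=O)OC(C)(C)OC1=O
F2 | step 10 | (2R,3S,10S)-5-hydroxy-2,3-dimethyl-6-(3-methylbut-2-enyl)-10-propyl-2,3,9,10-tetrahydro-4H,8H-pyrano[2,3-f]chromene-4,8-dione (C10 epimer of 19) | CCC[C@H]1CC(=O)Oc2c(CC=C(C)C)c(O)c3c(c12)O[C@H](C)[C@H](C)C3=O
F3 | step 2 | (2S,3S)-3-hydroxy-2-methylbutanoic acid | C[C@H](O)[C@H](C)C(=O)O
F4 | step 2 | (3S,4S)-3,4-dimethyloxetan-2-one | C[C@@H]1OC(=O)[C@H]1C
F5 | step 7 | (2R,3S)-5-hydroxy-6-iodo-2,3-dimethyl-7-(triisopropylsilyloxy)chroman-4-one | c1c(O[Si](C(C)C)(C(C)C)C(C)C)c(I)c(O)c2c1O[C@H](C)[C@H](C)C2=O
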